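**Plan**

1. Locants (lignan style): C7/C7' = ArCH–O, C8/C8' = ring-fusion CH, C9/C9' = OCH2. Ring A = C7–O–C9'–C8'–C8 (guaiacyl on C7); ring B = C7'–O–C9–C8–C8' (dihydrobenzofuranyl on C7').
2. Enabling feature: H7, H8, H8' and H7' all lie on one face of the dioxabicyclo[3.3.0]octane (both aryls endo), and each fusion carbon carries one OCH2 arm and one ArCH–O arm. The C8–C8' bond can therefore be closed as the tetrasubstituted C=C of a 2,5-dihydrofuran (ring A) from two 2-substituted allyl units held by the C7–O–C9' ether, and saturated last from the face away from both aryls.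
3. Cuts: C8=C8' (ring-closing metathesis); O–C9 of ring B (alkoxide displacement); C7'–C8' and C7–C8 (two aldehyde + 2-bromoallyl couplings); C7O–C9' (Williamson); in the dihydrobenzofuran C2–C3 (carbenoid C–H insertion), O–CH2Ar (Mitsunobu) and aryl–C3 (Pd/diazoacetate).
4. Forward: dihydrobenzofuran aldehyde (fragment 2) first; guaiacyl allylic alcohol (fragment 1) → 2-bromoallyl ether → union with fragment 2 → ring A → ring B → hydrogenation → desilylation.
5. Stereochemistry: cis C2/C3 of the dihydrobenzofuran from a chiral dirhodium carboxylate; C7 and C7' from ligand-controlled Nozaki–Hiyama–Kishi additions; C8 and C8' from syn hydrogenation of the flat bicyclic alkene anti to both aryl groups.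

Key step: step 15

Assumption: the facial sense of the chiral catalysts (Rh2(R-PTTL)4, PTTL = N-phthaloyl-tert-leucinate, in step 6; the CrCl2 complex of N-{2-[(S)-4-isopropyl-4,5-dihydrooxazol-2-yl]-6-methylphenyl}methanesulfonamide in steps 11 and 14) is taken over from simple aryl analogues; if it proves opposite, the mirror-image catalyst is used and nothing else changes.

**Route**

Step 1
Reactants: 1 vanillin
Product: 2 3-methoxy-4-(triisopropylsilyloxy)benzaldehyde
Conditions: TIPSCl, imidazole, DMF, rt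
Reagents that add atoms: triisopropylsilyl chloride, CC(C)[Si](Cl)(C(C)C)C(C)C
Why: Phenol O-silylation (silyl ether formation); the aryl TIPS ether should survive the alkoxide, hydride, organometallic and buffered HF·pyridine steps and falls to fluoride at the end.

Step 2
Reactants: 2 3-methoxy-4-(triisopropylsilyloxy)benzaldehyde
Product: 3 [3-methoxy-4-(triisopropylsilyloxy)phenyl]methanol
Conditions: NaBH4, MeOH, 0 °C
Reagents that add atoms: none
Why: Borohydride reduction of an aryl aldehyde to the benzylic alcohol, under which the aryl silyl ether is stable.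

Step 3
Reactants: 4 4-bromo-2-methoxyphenol
Product: 5 4-bromo-2-iodo-6-methoxyphenol
Conditions: NIS, TsOH·H2O (cat.), MeCN, 0 °C to rt
Reagents that add atoms: N-iodosuccinimide, O=C1CCC(=O)N1I
Why: Electrophilic aromatic iodination directed by the hydroxyl group, whose only free ortho position is attacked because the para position carries bromine.

Step 4
Reactants: 5 4-bromo-2-iodo-6-methoxyphenol; 3 [3-methoxy-4-(triisopropylsilyloxy)phenyl]methanol
Product: 6 5-bromo-1-iodo-3-methoxy-2-{[3-methoxy-4-(triisopropylsilyloxy)benzyl]oxy}benzene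
Conditions: PPh3, DIAD, THF, 0 °C to rt
Reagents that add atoms: none
Why: Mitsunobu etherification of an acidic ortho-halophenol with a primary benzylic alcohol, which avoids the unstable p-siloxybenzyl halide.

Step 5
Reactants: 6 the iodoarene benzyl ether; 7 ethyl diazoacetate
Product: 8 ethyl 2-(5-bromo-3-methoxy-2-{[3-methoxy-4-(triisopropylsilyloxy)benzyl]oxy}phenyl)-2-diazoacetate
Conditions: Pd(PPh3)4 (5 mol %), Ag2CO3 (0.5 equiv), Et3N, toluene, rt
Reagents that add atoms: none
Why: Palladium-catalysed cross-coupling of an aryl iodide with a diazoacetate with retention of the diazo group; zerovalent palladium inserts into C–I at room temperature and leaves C–Br untouched.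

Step 6
Reactants: 8 the aryl diazoacetate
Product: 9 ethyl (2S,3R)-5-bromo-7-methoxy-2-[3-methoxy-4-(triisopropylsilyloxy)phenyl]-2,3-dihydrobenzofuran-3-carboxylate (cis)
Conditions: Rh2(R-PTTL)4 (1 mol %), toluene, −60 °C, slow addition of 8
Reagents that add atoms: none
Why: Dirhodium-carbenoid intramolecular 1,5 C–H insertion into the benzylic ether methylene closes the dihydrofuran ring; the insertion is cis-selective and the chiral carboxylate ligands choose the carbenoid face, so C2 and C3 are set together, and the cis ester is kept away from base to avoid epimerisation to trans.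

Step 7
Reactants: 9 the cis ester
Product: 10 {(2S,3S)-5-bromo-7-methoxy-2-[3-methoxy-4-(triisopropylsilyloxy)phenyl]-2,3-dihydrobenzofuran-3-yl}methanol (cis)
Conditions: iBu2AlH (3 equiv), CH2Cl2, −78 to −40 °C; aq. Rochelle salt
Reagents that add atoms: none
Why: Hydride reduction of the ester to the primary alcohol under non-basic low-temperature conditions that preserve the cis relationship (C3 becomes S only through the priority change).

Step 8
Reactants: 10 the cis alcohol
Product: 11 (2S,3S)-5-bromo-7-methoxy-2-[3-methoxy-4-(triisopropylsilyloxy)phenyl]-3-[(triisopropylsilyloxy)methyl]-2,3-dihydrobenzofuran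
Conditions: TIPSCl, imidazole, DMF, rt
Reagents that add atoms: triisopropylsilyl chloride, CC(C)[Si](Cl)(C(C)C)C(C)C
Why: Silylation of the primary alcohol (silyl ether formation) so that it cannot compete in the later sulfonylation that closes ring B.

Step 9
Reactants: 11 the aryl bromide
Product: 13 (2S,3S)-7-methoxy-2-[3-methoxy-4-(triisopropylsilyloxy)phenyl]-3-[(triisopropylsilyloxy)methyl]-2,3-dihydrobenzofuran-5-carbaldehyde (fragment 2), via aryllithium 12 (not isolated)
Conditions: n-BuLi, THF, −78 °C; DMF; H2O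
Reagents that add atoms: N,N-dimethylformamide, CN(C)C=O
Why: Bromine–lithium exchange followed by formylation of the aryllithium with DMF; at −78 °C the exchange should outrun deprotonation at the benzylic C2–H.

Step 10
Reactants: 14 2-bromoprop-2-en-1-ol
Product: 15 [(2-bromoallyl)oxy](tert-butyl)dimethylsilane
Conditions: TBSCl, imidazole, CH2Cl2, rt
Reagents that add atoms: tert-butyldimethylsilyl chloride, CC(C)(C)[Si](C)(C)Cl
Why: Silylation of the primary alcohol (silyl ether formation) to mark the future C9 oxygen with a group that can be removed in the presence of aryl TIPS ethers.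

Step 11
Reactants: 2 3-methoxy-4-(triisopropylsilyloxy)benzaldehyde; 15 the 2-bromoallyl silyl ether
Product: 16 (R)-2-{[(tert-butyldimethylsilyl)oxy]methyl}-1-[3-methoxy-4-(triisopropylsilyloxy)phenyl]prop-2-en-1-ol (fragment 1)
Conditions: CrCl2 (10 mol %), (S)-oxazoline–sulfonamide ligand (11 mol %), Et3N, NiCl2(dmp) (2 mol %, dmp = 2,9-dimethyl-1,10-phenanthroline), Mn, Cp2ZrCl2, LiCl, MeCN, rt
Reagents that add atoms: none
Why: Catalytic asymmetric Nozaki–Hiyama–Kishi alkenylation, in which nickel activates the alkenyl bromide and the alkenylchromium adds to the aldehyde inside the chiral sulfonamide complex; the ligand selects the aldehyde face and sets C7 as R.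

Step 12
Reactants: 16 fragment 1; 17 2,3-dibromopropene
Product: 18 (R)-2-bromoallyl ether of 16 (TBS ether retained)
Conditions: NaH, THF, 0 °C; then 17, Bu4NI (cat.), 0 °C to rt
Reagents that add atoms: none
Why: Williamson etherification at the allylic bromide (the vinylic bromide is inert to SN2); the C7–O bond is untouched so the configuration is retained, and THF at 0 °C keeps 1,5-silyl migration slow.

Step 13
Reactants: 18 the bromoallyl ether
Product: 19 (R)-2-{[(2-bromoallyl)oxy][3-methoxy-4-(triisopropylsilyloxy)phenyl]methyl}prop-2-en-1-ol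
Conditions: HF·pyridine, pyridine, THF, 0 °C
Reagents that add atoms: none
Why: Fluoride-mediated cleavage of the primary alkyl TBS ether; buffered HF·pyridine should leave the aryl TIPS ether and the benzylic allylic ether intact, and the freed allylic alcohol later assists metathesis.

Step 14
Reactants: 19 the alkenyl bromide alcohol; 13 fragment 2
Product: 20 (7R,7'R)-diene diol (acyclic ring-closing metathesis precursor)
Conditions: CrCl2 (15 mol %), (S)-oxazoline–sulfonamide ligand (16 mol %), Et3N, NiCl2(dmp) (3 mol %), Mn, Cp2ZrCl2, LiCl, MeCN, rt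
Reagents that add atoms: none
Why: Second catalytic asymmetric Nozaki–Hiyama–Kishi alkenylation, aldehyde-selective and tolerant of the free hydroxyl; the same ligand antipode as in step 11 attacks the same aldehyde face and sets C7' as R, overriding the remote stereocentres.

Step 15
Reactants: 20 the diene diol
Product: 21 (7R,7'R)-3,4-disubstituted 2-aryl-2,5-dihydrofuran diol (ring A closed)
Conditions: RuCl2(=CH-C6H4-2-OiPr)(1,3-di-o-tolylimidazolidin-2-ylidene) (10 mol %), 2,6-dichloro-1,4-benzoquinone (10 mol %), toluene (0.005 M), 80 °C, argon sparge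
Reagents that add atoms: none
Why: A ruthenium alkylidene loads on one of the two 1,1-disubstituted alkenes (the free allylic hydroxyls favour loading), the tethered second alkene adds by [2+2] to a ruthenacyclobutane, and cycloreversion expels ethene and leaves the C8=C8' double bond. The closest known reaction type is ring-closing olefin metathesis to tetrasubstituted five-membered cyclic alkenes (2,5-dihydrofurans, cyclopentenes) with ruthenium carbenes carrying the less bulky N-o-tolyl NHC. Ring A is closed as a five-membered ring with the new alkene endocyclic and joining C8 to C8'; ring B is not formed in this step. No stereocentre is created: C7 (R) and C7' (R) are untouched, and C8 and C8' are deliberately left trigonal so that both are set later in one syn hydrogenation of a flat bicycle. The step needs ring closure to win over oligomerisation and over hydride-induced isomerisation of the allylic alcohols; the five-atom C8–C7–O–C9'–C8' tether (one possible diene pairing, five-ring closure), high dilution, removal of ethene and the benzoquinone additive should secure this.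

Step 16
Reactants: 21 the dihydrofuran diol
Product: 23 (1R,4R)-1,4-diaryl-1H,3H,4H,6H-furo[3,4-c]furan (bicyclic alkene), via primary allylic tosylate 22 (not isolated)
Conditions: NaH (2.2 equiv), THF, 0 °C; 1-(p-toluenesulfonyl)imidazole (1.05 equiv), 0 °C to rt
Reagents that add atoms: none
Why: One-pot cyclodehydration of a 1,4-diol, in which the less hindered primary allylic alkoxide is sulfonylated and the C7' alkoxide displaces the tosylate (intramolecular Williamson, 5-exo-tet) to close ring B; the C7'–O bond is never broken, so C7' is retained.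

Step 17
Reactants: 23 the bicyclic alkene
Product: 24 tris-TIPS ether of the target
Conditions: H2 (1 atm), [Ir(cod)(PCy3)(py)]PF6 (5 mol %), CH2Cl2, rt
Reagents that add atoms: none
Why: Homogeneous iridium-catalysed hydrogenation of a tetrasubstituted alkene; syn delivery of H2 to the flat bicyclo[3.3.0]oct-1(5)-ene from the face opposite both aryl groups sets C8 and C8' (S,S), folds the bicycle cis and leaves both aryls endo, and this catalyst should not hydrogenolyse the benzylic C–O bonds.

Step 18
Reactants: 24 the tris-TIPS ether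
Product: 25 target CNP0303197.1
Conditions: Bu4NF (3.5 equiv), AcOH (3.5 equiv), THF, 0 °C to rt
Reagents that add atoms: none
Why: Fluoride-mediated global desilylation of two aryl and one alkyl TIPS ether; acetic acid buffering keeps the medium near neutral so that the endo benzylic ethers and the cis-dihydrobenzofuran should not epimerise.

**Compound list**

1 | vanillin | COc1cc(C=O)ccc1O | starting material
2 | 3-methoxy-4-(triisopropylsilyloxy)benzaldehyde | COc1cc(C=O)ccc1O[Si](C(C)C)(C(C)C)C(C)C | intermediate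
3 | [3-methoxy-4-(triisopropylsilyloxy)phenyl]methanol | COc1cc(CO)ccc1O[Si](C(C)C)(C(C)C)C(C)C | intermediate
4 | 4-bromo-2-methoxyphenol | COc1cc(Br)ccc1O | starting material
5 | 4-bromo-2-iodo-6-methoxyphenol | COc1cc(Br)cc(I)c1O | intermediate
6 | 5-bromo-1-iodo-3-methoxy-2-{[3-methoxy-4-(triisopropylsilyloxy)benzyl]oxy}benzene | COc1cc(Br)cc(I)c1OCc1ccc(O[Si](C(C)C)(C(C)C)C(C)C)c(OC)c1 | intermediate
7 | ethyl diazoacetate | CCOC(=O)C=[N+]=[N-] | starting material
8 | ethyl 2-(5-bromo-3-methoxy-2-{[3-methoxy-4-(triisopropylsilyloxy)benzyl]oxy}phenyl)-2-diazoacetate | CCOC(=O)C(=[N+]=[N-])c1cc(Br)cc(OC)c1OCc1ccc(O[Si](C(C)C)(C(C)C)C(C)C)c(OC)c1 | intermediate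
9 | ethyl (2S,3R)-5-bromo-7-methoxy-2-[3-methoxy-4-(triisopropylsilyloxy)phenyl]-2,3-dihydrobenzofuran-3-carboxylate (cis) | Brc1cc(OC)c2c(c1)[C@@H](C(=O)OCC)[C@@H](c1ccc(O[Si](C(C)C)(C(C)C)C(C)C)c(OC)c1)O2 | intermediate
10 | {(2S,3S)-5-bromo-7-methoxy-2-[3-methoxy-4-(triisopropylsilyloxy)phenyl]-2,3-dihydrobenzofuran-3-yl}methanol (cis) | Brc1cc(OC)c2c(c1)[C@@H](CO)[C@@H](c1ccc(O[Si](C(C)C)(C(C)C)C(C)C)c(OC)c1)O2 | intermediate
11 | (2S,3S)-5-bromo-7-methoxy-2-[3-methoxy-4-(triisopropylsilyloxy)phenyl]-3-[(triisopropylsilyloxy)methyl]-2,3-dihydrobenzofuran | Brc1cc(OC)c2c(c1)[C@@H](CO[Si](C(C)C)(C(C)C)C(C)C)[C@@H](c1ccc(O[Si](C(C)C)(C(C)C)C(C)C)c(OC)c1)O2 | intermediate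
12 | 5-lithio derivative of 11 (aryllithium) | [Li]c1cc(OC)c2c(c1)[C@@H](CO[Si](C(C)C)(C(C)C)C(C)C)[C@@H](c1ccc(O[Si](C(C)C)(C(C)C)C(C)C)c(OC)c1)O2 | intermediate
13 | (2S,3S)-7-methoxy-2-[3-methoxy-4-(triisopropylsilyloxy)phenyl]-3-[(triisopropylsilyloxy)methyl]-2,3-dihydrobenzofuran-5-carbaldehyde (fragment 2) | O=Cc1cc(OC)c2c(c1)[C@@H](CO[Si](C(C)C)(C(C)C)C(C)C)[C@@H](c1ccc(O[Si](C(C)C)(C(C)C)C(C)C)c(OC)c1)O2 | intermediate
14 | 2-bromoprop-2-en-1-ol | OCC(Br)=C | starting material
15 | [(2-bromoallyl)oxy](tert-butyl)dimethylsilane | C=C(Br)CO[Si](C)(C)C(C)(C)C | intermediate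
16 | (R)-2-{[(tert-butyldimethylsilyl)oxy]methyl}-1-[3-methoxy-4-(triisopropylsilyloxy)phenyl]prop-2-en-1-ol (fragment 1) | COc1cc([C@@H](O)C(=C)CO[Si](C)(C)C(C)(C)C)ccc1O[Si](C(C)C)(C(C)C)C(C)C | intermediate
17 | 2,3-dibromopropene | C=C(Br)CBr | starting material
18 | (R)-2-bromoallyl ether of 16 | COc1cc([C@@H](OCC(Br)=C)C(=C)CO[Si](C)(C)C(C)(C)C)ccc1O[Si](C(C)C)(C(C)C)C(C)C | intermediate
19 | (R)-2-{[(2-bromoallyl)oxy][3-methoxy-4-(triisopropylsilyloxy)phenyl]methyl}prop-2-en-1-ol | COc1cc([C@@H](OCC(Br)=C)C(=C)CO)ccc1O[Si](C(C)C)(C(C)C)C(C)C | intermediate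
20 | (7R,7'R)-diene diol: bis(2-substituted allyl) ether with free C9–OH and C7'–OH | COc1cc([C@@H](OCC(=C)[C@H](O)c2cc(OC)c3c(c2)[C@@H](CO[Si](C(C)C)(C(C)C)C(C)C)[C@@H](c2ccc(O[Si](C(C)C)(C(C)C)C(C)C)c(OC)c2)O3)C(=C)CO)ccc1O[Si](C(C)C)(C(C)C)C(C)C | intermediate
21 | (7R,7'R)-2-aryl-3-(hydroxymethyl)-4-[aryl(hydroxy)methyl]-2,5-dihydrofuran (ring A) | COc1cc([C@H]2OCC([C@H](O)c3cc(OC)c4c(c3)[C@@H](CO[Si](C(C)C)(C(C)C)C(C)C)[C@@H](c3ccc(O[Si](C(C)C)(C(C)C)C(C)C)c(OC)c3)O4)=C2CO)ccc1O[Si](C(C)C)(C(C)C)C(C)C | intermediate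
22 | primary allylic tosylate of 21 | COc1cc([C@H]2OCC([C@H](O)c3cc(OC)c4c(c3)[C@@H](CO[Si](C(C)C)(C(C)C)C(C)C)[C@@H](c3ccc(O[Si](C(C)C)(C(C)C)C(C)C)c(OC)c3)O4)=C2COS(=O)(=O)c2ccc(C)cc2)ccc1O[Si](C(C)C)(C(C)C)C(C)C | intermediate
23 | (1R,4R)-1,4-diaryl-1H,3H,4H,6H-furo[3,4-c]furan (both aryls on one face) | COc1cc([C@H]2OCC3=C2CO[C@@H]3c2cc(OC)c3c(c2)[C@@H](CO[Si](C(C)C)(C(C)C)C(C)C)[C@@H](c2ccc(O[Si](C(C)C)(C(C)C)C(C)C)c(OC)c2)O3)ccc1O[Si](C(C)C)(C(C)C)C(C)C | intermediate
24 | tris-TIPS ether of the target, (1S,3aS,4S,6aS)-furofuran with both aryls endo (C7 and C7' become S by priority change only) | COc1cc([C@H]2OC[C@@H]3[C@H]2CO[C@@H]3c2cc(OC)c3c(c2)[C@@H](CO[Si](C(C)C)(C(C)C)C(C)C)[C@@H](c2ccc(O[Si](C(C)C)(C(C)C)C(C)C)c(OC)c2)O3)ccc1O[Si](C(C)C)(C(C)C)C(C)C | intermediate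
25 | CNP0303197.1 | COc1cc([C@H]2OC[C@@H]3[C@H]2CO[C@@H]3c2cc(OC)c3c(c2)[C@@H](CO)[C@@H](c2ccc(O)c(OC)c2)O3)ccc1O | target

**Count and risks**

Total steps: 18. Longest linear sequence: 13 (steps 1, 2, 4, 5, 6, 7, 8, 9, 14, 15, 16, 17, 18).

Step 15. Ring closure to the tetrasubstituted alkene may be too slow at two hindered 1,1-disubstituted olefins, so that catalyst decay and hydride-induced isomerisation of the allylic alcohols take over. Fallback by relay metathesis, setting out from 2 and rejoining at 21. Commercial 4-[(tert-butyldimethylsilyl)oxy]but-2-yn-1-ol is subjected to hydroxyl-directed trans-hydroalumination with NaAlH2(OCH2CH2OMe)2 and iodination, which should give (Z)-4-[(tert-butyldimethylsilyl)oxy]-3-iodobut-2-en-1-ol F1. O-Allylation (NaH, allyl bromide) gives the relay alkenyl iodide F2. Coupling of F2 with 2 under the conditions of step 11 should give the relay-armed allylic alcohol F3. The operations of steps 12, 13 and 14 (17; HF·pyridine; 13) then give the bromoallyl ether F4, the primary alcohol F5 and the triene diol F6. With the same ruthenium carbene, the catalyst now loads on the unhindered terminal allyl ether, expels 2,5-dihydrofuran and is delivered directly onto C8 as its alkylidene, from where closure onto the C8' methylidene should give 21.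

Step 14. Facial control by the chiral chromium complex may be insufficient at the large aryl aldehyde, giving both C7' epimers. Fallback by ketone reduction, setting out from 18 and 13 and rejoining at 20. Coupling of 18 with 13 without the chiral ligand (CrCl2, NiCl2(dmp), Mn, Cp2ZrCl2) gives the C7'-epimeric allylic alcohols F7. MnO2 oxidation of the benzylic allylic alcohol gives the aryl enone F8. Corey–Bakshi–Shibata reduction with (R)-2-methyl-CBS-oxazaborolidine and catecholborane at −78 °C (aryl as the large group) should give the single (7'R) alcohol F9. HF·pyridine as in step 13 then gives 20.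

Step 17. Hydrogen uptake at the strained tetrasubstituted alkene may be slow, and acidic iridium hydride species may ionise or isomerise the benzylic allylic ethers before reduction. Fallback by reordering, setting out from 21 and rejoining at 24. The monocyclic dihydrofuran 21 is hydrogenated over 5% Rh on Al2O3 (H2, EtOAc, non-acidic, little hydrogenolysis), where addition anti to the C7 aryl should give the all-cis tetrahydrofuran diol F10. The sulfonylation and displacement of step 16 (NaH, 1-(p-toluenesulfonyl)imidazole), passing through the primary tosylate F11, then close ring B with retention at C7' and give 24.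

**Further compounds**

F1 | step 15 | (Z)-4-[(tert-butyldimethylsilyl)oxy]-3-iodobut-2-en-1-ol | OC/C=C(\I)CO[Si](C)(C)C(C)(C)C
F2 | step 15 | (Z)-{[4-(allyloxy)-2-iodobut-2-en-1-yl]oxy}(tert-butyl)dimethylsilane | C=CCOC/C=C(\I)CO[Si](C)(C)C(C)(C)C
F3 | step 15 | (R,Z)-relay-armed allylic alcohol (analogue of 16 with an allyloxymethyl group on the alkene terminus) | COc1cc([C@@H](O)/C(CO[Si](C)(C)C(C)(C)C)=C\COCC=C)ccc1O[Si](C(C)C)(C(C)C)C(C)C
F4 | step 15 | 2-bromoallyl ether of F3 | COc1cc([C@@H](OCC(Br)=C)/C(CO[Si](C)(C)C(C)(C)C)=C\COCC=C)ccc1O[Si](C(C)C)(C(C)C)C(C)C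
F5 | step 15 | primary alcohol from F4 | COc1cc([C@@H](OCC(Br)=C)/C(CO)=C\COCC=C)ccc1O[Si](C(C)C)(C(C)C)C(C)C
F6 | step 15 | (7R,7'R)-relay triene diol | COc1cc([C@@H](OCC(=C)[C@H](O)c2cc(OC)c3c(c2)[C@@H](CO[Si](C(C)C)(C(C)C)C(C)C)[C@@H](c2ccc(O[Si](C(C)C)(C(C)C)C(C)C)c(OC)c2)O3)/C(CO)=C\COCC=C)ccc1O[Si](C(C)C)(C(C)C)C(C)C
F7 | step 14 | C7'-epimeric allylic alcohols (C9 TBS ether) | COc1cc([C@@H](OCC(=C)C(O)c2cc(OC)c3c(c2)[C@@H](CO[Si](C(C)C)(C(C)C)C(C)C)[C@@H](c2ccc(O[Si](C(C)C)(C(C)C)C(C)C)c(OC)c2)O3)C(=C)CO[Si](C)(C)C(C)(C)C)ccc1O[Si](C(C)C)(C(C)C)C(C)C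
F8 | step 14 | aryl enone (C7' ketone) | COc1cc([C@@H](OCC(=C)C(=O)c2cc(OC)c3c(c2)[C@@H](CO[Si](C(C)C)(C(C)C)C(C)C)[C@@H](c2ccc(O[Si](C(C)C)(C(C)C)C(C)C)c(OC)c2)O3)C(=C)CO[Si](C)(C)C(C)(C)C)ccc1O[Si](C(C)C)(C(C)C)C(C)C
F9 | step 14 | (7R,7'R)-allylic alcohol (C9 TBS ether) | COc1cc([C@@H](OCC(=C)[C@H](O)c2cc(OC)c3c(c2)[C@@H](CO[Si](C(C)C)(C(C)C)C(C)C)[C@@H](c2ccc(O[Si](C(C)C)(C(C)C)C(C)C)c(OC)c2)O3)C(=C)CO[Si](C)(C)C(C)(C)C)ccc1O[Si](C(C)C)(C(C)C)C(C)C
F10 | step 17 | all-cis 2-aryl-3-(hydroxymethyl)-4-[aryl(hydroxy)methyl]tetrahydrofuran | COc1cc([C@H]2OC[C@@H]([C@H](O)c3cc(OC)c4c(c3)[C@@H](CO[Si](C(C)C)(C(C)C)C(C)C)[C@@H](c3ccc(O[Si](C(C)C)(C(C)C)C(C)C)c(OC)c3)O4)[C@H]2CO)ccc1O[Si](C(C)C)(C(C)C)C(C)C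
F11 | step 17 | primary tosylate of F10 | COc1cc([C@H]2OC[C@@H]([C@H](O)c3cc(OC)c4c(c3)[C@@H](CO[Si](C(C)C)(C(C)C)C(C)C)[C@@H](c3ccc(O[Si](C(C)C)(C(C)C)C(C)C)c(OC)c3)O4)[C@H]2COS(=O)(=O)c2ccc(C)cc2)ccc1O[Si](C(C)C)(C(C)C)C(C)C
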